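**Plan**

1. Locants follow 2H-chromene numbering (O1, C2, C3, C4, C4a, C5–C8, C8a). Ring A is the oxygenated benzene ring, ring B the pyran ring, ring C the 4-methoxyphenyl ring.
2. Retrosynthesis, late cuts: the 7-OH is masked as a MOM ether, the 1,2-diketone goes back to the benzyl ketone, the 5-OMe to a free 5-OH, and the C3=C4 double bond to a 4-phenylsulfonyl chroman.
3. Central cut: C2–C3 and C4–C4a of ring B together, leaving a 2-aryloxy-2-methylpropanoic acid on ring A and phenyl vinyl sulfone as the C3–C4 unit. Then O1–C2 (phenol plus ethyl 2-bromo-2-methylpropanoate) and the aryl–acyl bond (phloroglucinol plus 4-methoxyphenylacetic acid).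
4. Forward: rings A and C are bought. Ring A is acylated, its para-OH alkylated, one of the two equivalent chelated OH groups protected, and the acid freed. Ring B is then built in one operation by a decarboxylative photoredox radical (4+2) annulation. The sulfone helper is eliminated through an ortho-quinone methide, O5 is methylated, the CH2 is oxidised and the MOM group removed.
5. Enabling feature: C2 is a gem-dimethyl carbon on the aryl ether oxygen O1, so decarboxylation gives a stabilised, nucleophilic tertiary α-aryloxy radical. It sits four atoms (C2, O1, C8a, C4a) from an oxygen-flanked ortho C–H of the electron-rich ring A.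
6. Stereochemistry: the target has no stereocentre. The only one on the route (C4 of the sulfonyl chroman) forms as a racemate and is erased by the elimination.

Key step: step 5

**Route**

Step 1
Reactants: 1 phloroglucinol (benzene-1,3,5-triol); 2 4-methoxyphenylacetic acid
Product: 3 2-(4-methoxyphenyl)-1-(2,4,6-trihydroxyphenyl)ethanone
Conditions: BF3·OEt2 (solvent and promoter), 80 °C; then aq. NaOAc
Reagents that add atoms: none
Why: Friedel–Crafts acylation of the symmetrical triol by the BF3-activated acid; the three ring C–H positions are equivalent and the aryl ketone formed deactivates ring A against a second acylation.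

Step 2
Reactants: 3 2-(4-methoxyphenyl)-1-(2,4,6-trihydroxyphenyl)ethanone; 4 ethyl 2-bromo-2-methylpropanoate
Product: 5 ethyl 2-{3,5-dihydroxy-4-[(4-methoxyphenyl)acetyl]phenoxy}-2-methylpropanoate
Conditions: K2CO3 (1.2 equiv), DMF, 60 °C
Reagents that add atoms: none
Why: Williamson-type O-alkylation of a para-acylphenoxide with a tertiary α-bromo ester (the fibrate ether synthesis); only the 4-OH is free of the hydrogen bond to the ketone and is the most acidic, so one equivalent of carbonate should alkylate it selectively.

Step 3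
Reactants: 5 ethyl 2-{3,5-dihydroxy-4-[(4-methoxyphenyl)acetyl]phenoxy}-2-methylpropanoate
Product: 6 ethyl 2-{3-hydroxy-5-(methoxymethoxy)-4-[(4-methoxyphenyl)acetyl]phenoxy}-2-methylpropanoate
Conditions: MOMCl (1.2 equiv), i-Pr2NEt, CH2Cl2, 0 °C to rt
Reagents that add atoms: chloromethyl methyl ether (MOMCl), COCCl
Why: acetal protection of a phenol; the two chelated OH groups are equivalent, and once one is etherified the other is held in a stronger hydrogen bond to the ketone and should resist a second alkylation, the usual outcome for 2,6-dihydroxyaryl ketones.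

Step 4
Reactants: 6 ethyl 2-{3-hydroxy-5-(methoxymethoxy)-4-[(4-methoxyphenyl)acetyl]phenoxy}-2-methylpropanoate
Product: 7 2-{3-hydroxy-5-(methoxymethoxy)-4-[(4-methoxyphenyl)acetyl]phenoxy}-2-methylpropanoic acid
Conditions: LiOH·H2O, THF/MeOH/H2O, 50 °C, argon; then 1 M HCl to pH 4 at 0 °C
Reagents that add atoms: lithium hydroxide, [Li+].[OH-]
Why: saponification of the hindered ethyl ester; the MOM acetal, the aryl ethers and the benzyl ketone are stable to hydroxide, and exclusion of air avoids autoxidation of the ketone enolate.

Step 5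
Reactants: 7 2-{3-hydroxy-5-(methoxymethoxy)-4-[(4-methoxyphenyl)acetyl]phenoxy}-2-methylpropanoic acid; 8 N-hydroxyphthalimide; 9 phenyl vinyl sulfone
Product: 11 racemic 1-[5-hydroxy-7-(methoxymethoxy)-2,2-dimethyl-4-(phenylsulfonyl)-3,4-dihydro-2H-chromen-6-yl]-2-(4-methoxyphenyl)ethanone, via redox-active ester 10 (not isolated)
Conditions: N,N'-diisopropylcarbodiimide (DIC), DMAP (cat.), CH2Cl2, rt; filter, evaporate; then 9 (3 equiv), fac-Ir(ppy)3 (tris(2-phenylpyridinato)iridium, 1 mol %), degassed MeCN, blue LEDs (450 nm), rt
Reagents that add atoms: none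
Why: Carbodiimide coupling gives N-acyloxyphthalimide 10, which excited fac-Ir(ppy)3 reduces by one electron; loss of CO2 and phthalimide anion leaves the tertiary α-aryloxy radical at C2, which adds to the CH2 terminus of phenyl vinyl sulfone (C2–C3 bond), and the electrophilic α-sulfonyl radical so formed attacks the ortho carbon of ring A (C4–C4a bond), after which the tetravalent iridium complex oxidises the cyclohexadienyl radical and phthalimide anion removes the proton, closing a redox-neutral cycle. The closest known reaction type is the photoredox radical (4+2) annulation of N-acyloxyphthalimides of α-aryloxy acids with electron-poor alkenes to chromans, applied here to a fibrate-type acid. Ring B closes by a six-membered homolytic aromatic substitution (6-exo-trig with respect to the C4a=C5 bond of ring A), helped by the gem-dimethyl group at C2. The one new stereocentre, C4, needs no control and forms as a racemate, since step 6 removes it. The step needs regioselectivity between the two non-equivalent ortho C–H positions of ring A, and closure beside the free hydrogen-bonded OH should be favoured because the other position is screened by the MOM ether, whose CH2OCH3 arm is turned toward that C–H by the neighbouring acyl group and would clash with the peri sulfonyl group, in line with the known preference of chelated 2-hydroxyaryl ketones for ring closure at the carbon beside the chelated OH. Polarity matching (nucleophilic radical to electron-poor alkene, electrophilic radical to an arene carbon that is ortho or para to three oxygens and meta to the acyl group) fixes the order of the two bond formations and holds back oligomerisation of the sulfone.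

Step 6
Reactants: 11 racemic 1-[5-hydroxy-7-(methoxymethoxy)-2,2-dimethyl-4-(phenylsulfonyl)-3,4-dihydro-2H-chromen-6-yl]-2-(4-methoxyphenyl)ethanone
Product: 14 1-[5-methoxy-7-(methoxymethoxy)-2,2-dimethyl-2H-chromen-6-yl]-2-(4-methoxyphenyl)ethanone, via ortho-quinone methide 12 (not isolated), via 5-hydroxychromene 13 (not isolated)
Conditions: K2CO3 (3 equiv), MeI (3 equiv), acetone, 50 °C
Reagents that add atoms: iodomethane (MeI), CI
Why: the phenoxide at O5 expels benzenesulfinate from the benzylic C4 (the standard base-induced generation of ortho-quinone methides from 2-(sulfonylalkyl)phenols), quinone methide 12 tautomerises by loss of a C3 proton to the aromatic phenoxide of chromene 13, and MeI then O-methylates this phenoxide while the 7-oxygen stays masked.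

Step 7
Reactants: 14 1-[5-methoxy-7-(methoxymethoxy)-2,2-dimethyl-2H-chromen-6-yl]-2-(4-methoxyphenyl)ethanone
Product: 15 1-[5-methoxy-7-(methoxymethoxy)-2,2-dimethyl-2H-chromen-6-yl]-2-(4-methoxyphenyl)ethane-1,2-dione
Conditions: SeO2 (1.5 equiv), pyridine (2 equiv), 1,4-dioxane, 90 °C
Reagents that add atoms: selenium dioxide, O=[Se]=O
Why: Riley oxidation of the only enolisable position, the benzylic CH2 of the deoxybenzoin, to the 1,2-diketone; ring B offers no allylic C–H (C2 is quaternary) for the competing ene reaction, and pyridine buffers the selenous acid so that the MOM acetal and the chromene should survive.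

Step 8
Reactants: 15 1-[5-methoxy-7-(methoxymethoxy)-2,2-dimethyl-2H-chromen-6-yl]-2-(4-methoxyphenyl)ethane-1,2-dione
Product: 16 1-(7-hydroxy-5-methoxy-2,2-dimethyl-2H-chromen-6-yl)-2-(4-methoxyphenyl)ethane-1,2-dione (CNP0170833.0)
Conditions: 3 M aq. HCl, THF, 40 °C
Reagents that add atoms: none
Why: acid hydrolysis of the MOM acetal, which is especially labile ortho to a carbonyl group; the aryl methyl ethers, the diketone and the 2,2-dimethylchromene should tolerate these conditions, and methanol is left out so that the diketone is not ketalised.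

**Compound list**

1 | phloroglucinol (benzene-1,3,5-triol) | Oc1cc(O)cc(O)c1 | starting material
2 | 4-methoxyphenylacetic acid | COc1ccc(CC(=O)O)cc1 | starting material
3 | 2-(4-methoxyphenyl)-1-(2,4,6-trihydroxyphenyl)ethanone | COc1ccc(CC(=O)c2c(O)cc(O)cc2O)cc1 | intermediate
4 | ethyl 2-bromo-2-methylpropanoate | CCOC(=O)C(C)(C)Br | starting material
5 | ethyl 2-{3,5-dihydroxy-4-[(4-methoxyphenyl)acetyl]phenoxy}-2-methylpropanoate | CCOC(=O)C(C)(C)Oc1cc(O)c(C(=O)Cc2ccc(OC)cc2)c(O)c1 | intermediate
6 | ethyl 2-{3-hydroxy-5-(methoxymethoxy)-4-[(4-methoxyphenyl)acetyl]phenoxy}-2-methylpropanoate | CCOC(=O)C(C)(C)Oc1cc(O)c(C(=O)Cc2ccc(OC)cc2)c(OCOC)c1 | intermediate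
7 | 2-{3-hydroxy-5-(methoxymethoxy)-4-[(4-methoxyphenyl)acetyl]phenoxy}-2-methylpropanoic acid | OC(=O)C(C)(C)Oc1cc(O)c(C(=O)Cc2ccc(OC)cc2)c(OCOC)c1 | intermediate
8 | N-hydroxyphthalimide | O=C1c2ccccc2C(=O)N1O | starting material
9 | phenyl vinyl sulfone | C=CS(=O)(=O)c1ccccc1 | starting material
10 | 1,3-dioxoisoindolin-2-yl 2-{3-hydroxy-5-(methoxymethoxy)-4-[(4-methoxyphenyl)acetyl]phenoxy}-2-methylpropanoate (redox-active ester, not isolated) | O=C(ON1C(=O)c2ccccc2C1=O)C(C)(C)Oc1cc(O)c(C(=O)Cc2ccc(OC)cc2)c(OCOC)c1 | intermediate
11 | racemic 1-[5-hydroxy-7-(methoxymethoxy)-2,2-dimethyl-4-(phenylsulfonyl)-3,4-dihydro-2H-chromen-6-yl]-2-(4-methoxyphenyl)ethanone | COc1ccc(CC(=O)c2c(OCOC)cc3OC(C)(C)CC(S(=O)(=O)c4ccccc4)c3c2O)cc1 | intermediate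
12 | 7-(methoxymethoxy)-6-[(4-methoxyphenyl)acetyl]-2,2-dimethyl-2,3-dihydro-5H-chromen-5-one (ortho-quinone methide, not isolated) | COc1ccc(CC(=O)C2=C(OCOC)C=C3OC(C)(C)CC=C3C2=O)cc1 | intermediate
13 | 1-[5-hydroxy-7-(methoxymethoxy)-2,2-dimethyl-2H-chromen-6-yl]-2-(4-methoxyphenyl)ethanone (not isolated) | COc1ccc(CC(=O)c2c(OCOC)cc3OC(C)(C)C=Cc3c2O)cc1 | intermediate
14 | 1-[5-methoxy-7-(methoxymethoxy)-2,2-dimethyl-2H-chromen-6-yl]-2-(4-methoxyphenyl)ethanone | COc1ccc(CC(=O)c2c(OCOC)cc3OC(C)(C)C=Cc3c2OC)cc1 | intermediate
15 | 1-[5-methoxy-7-(methoxymethoxy)-2,2-dimethyl-2H-chromen-6-yl]-2-(4-methoxyphenyl)ethane-1,2-dione | COc1ccc(C(=O)C(=O)c2c(OCOC)cc3OC(C)(C)C=Cc3c2OC)cc1 | intermediate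
16 | 1-(7-hydroxy-5-methoxy-2,2-dimethyl-2H-chromen-6-yl)-2-(4-methoxyphenyl)ethane-1,2-dione | COc1ccc(C(=O)C(=O)c2c(O)cc3c(c2OC)C=CC(C)(C)O3)cc1 | target

**Summary**

Total step count: 8. Longest linear sequence: 8 steps (from 1 and 2 to 16).

Steps most likely to fail, riskiest first:

Step 5. What may go wrong: ring closure at the other ortho C–H of ring A, over-oxidation of the α-aryloxy radical to an oxocarbenium ion with loss of the side chain, or conjugate addition to the sulfone without cyclisation. The fallback builds ring B by known pericyclic chemistry and sets out from 3. The 4-OH of 3 is alkylated with 3-chloro-3-methylbut-1-yne (K2CO3, KI, CuI cat., acetone, 60 °C) to give 1-[2,6-dihydroxy-4-(2-methylbut-3-yn-2-yloxy)phenyl]-2-(4-methoxyphenyl)ethanone F1. One chelated OH is protected (MOMCl, i-Pr2NEt, CH2Cl2) to give 1-[2-hydroxy-6-(methoxymethoxy)-4-(2-methylbut-3-yn-2-yloxy)phenyl]-2-(4-methoxyphenyl)ethanone F2. Heating F2 in N,N-diethylaniline at 180 °C should trigger the aryl propargyl ether Claisen rearrangement, 1,5-hydrogen shift and oxa-6π electrocyclisation, closing beside the chelated OH. This comes back to the route at 13, which is isolated and methylated with K2CO3 and MeI as in step 6 to give 14.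

Step 7. What may go wrong: attack of the electrophilic selenium reagent on the electron-rich C3=C4 double bond, or over-oxidation with C–C cleavage of the diketone. The fallback sets out from 14 and replaces the Riley oxidation by enolate hydroxylation and alcohol oxidation. Deprotonation with KN(SiMe3)2 in THF at −78 °C and trapping with 3-phenyl-2-(phenylsulfonyl)oxaziridine should give racemic 2-hydroxy-1-[5-methoxy-7-(methoxymethoxy)-2,2-dimethyl-2H-chromen-6-yl]-2-(4-methoxyphenyl)ethanone F3. Oxidation of F3 with 1,1,1-triacetoxy-1,1-dihydro-1,2-benziodoxol-3(1H)-one (DMP), NaHCO3, CH2Cl2, rt comes back to the route at 15.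

Step 2. What may go wrong: slow substitution at the tertiary bromide, with competing elimination to ethyl methacrylate, double O-alkylation or C-alkylation of ring A. The fallback sets out from 3 and uses a Bargellini-type reaction. Treatment with 1,1,1-trichloro-2-methylpropan-2-ol and NaOH in acetone (0 °C to rt) should give 2-{3,5-dihydroxy-4-[(4-methoxyphenyl)acetyl]phenoxy}-2-methylpropanoic acid F4 directly. Carboxylate-selective esterification of F4 (EtI, KHCO3, DMF, rt) comes back to the route at 5.

**Further compounds**

F1 | step 5 | 1-[2,6-dihydroxy-4-(2-methylbut-3-yn-2-yloxy)phenyl]-2-(4-methoxyphenyl)ethanone | COc1ccc(CC(=O)c2c(O)cc(OC(C)(C)C#C)cc2O)cc1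
F2 | step 5 | 1-[2-hydroxy-6-(methoxymethoxy)-4-(2-methylbut-3-yn-2-yloxy)phenyl]-2-(4-methoxyphenyl)ethanone | COc1ccc(CC(=O)c2c(O)cc(OC(C)(C)C#C)cc2OCOC)cc1
F3 | step 7 | racemic 2-hydroxy-1-[5-methoxy-7-(methoxymethoxy)-2,2-dimethyl-2H-chromen-6-yl]-2-(4-methoxyphenyl)ethanone | COc1ccc(C(O)C(=O)c2c(OCOC)cc3OC(C)(C)C=Cc3c2OC)cc1
F4 | step 2 | 2-{3,5-dihydroxy-4-[(4-methoxyphenyl)acetyl]phenoxy}-2-methylpropanoic acid | OC(=O)C(C)(C)Oc1cc(O)c(C(=O)Cc2ccc(OC)cc2)c(O)c1
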